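(The runs stem from a simulated flask with constants of no real substance; noise was put on by code.)

The early readings of these runs bear on the orders and the last readings on what is still to come, so I read the tables below at both ends.

| flask | starting material | partner | free catalyst | time |
|---|---|---|---|---|
| north-west | 200 mM | 500 mM | 20.0 mM |  |
| east | 80.0 mM | 380 mM | 20.0 mM |  |
| south-east | 200 mM | 250 mM | 20.0 mM |  |
| north | 400 mM | 500 mM | 20.0 mM |  |
| south | 200 mM | 500 mM | 20.0 mM | 60 min |

| north-west run: time / min | north-west run: [product] / mM | east run: time / min | east run: [product] / mM | south-east run: time / min | south-east run: [product] / mM | north run: time / min | north run: [product] / mM |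
|---|---|---|---|---|---|---|---|
| 1.2 | 35.2 | 1.2 | 11.4 | 1.2 | 19.7 | 1.2 | 75.2 |
| 2.5 | 59.0 | 2.5 | 18.9 | 2.5 | 34.4 | 2.5 | 108.7 |
| 3.8 | 70.9 | 3.8 | 24.1 | 3.8 | 42.1 | 3.8 | 133.1 |
| 5.0 | 75.1 | 5.0 | 25.7 | 5.0 | 43.4 | 5.0 | 143.6 |
| 6.2 | 80.1 | 6.2 | 26.7 | 6.2 | 46.0 | 6.2 | 150.0 |
| 7.5 | 84.0 | 7.5 | 31.6 | 7.5 | 49.4 | 7.5 | 153.9 |
| 8.8 | 87.4 | 8.8 | 29.8 | 8.8 | 51.1 | 8.8 | 157.1 |
| 10 | 89.1 | 10 | 27.2 | 10 | 50.2 | 10 | 161.7 |

(scatter of a reading: 2 mM)

- Overall: starting material + partner -> product, with free catalyst as catalyst.
- Constant volume, constant temperature.
- An order is taken over about fifteen percent of the charge, up and down.

- apparent order in [starting material] of the starting rate, round the charge of the north-west run (the rate where two percent of its starting material have turned into product) (one fixed amount of product, the same in the runs compared)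
- apparent order in [partner] of the starting rate, round the charge of the north-west run (the rate where two percent of its starting material have turned into product)
- product in the south run at 60 min, as a share of the starting material charged

The top rows come first. From the north-west run to the north run, [starting material] goes from 200 mM to 400 mM and the first reading from 35.2 mM to 75.2 mM, an apparent order of 1.10. From the north-west run to the south-east run, [partner] goes from 500 mM to 250 mM and the first reading falls to 19.7 mM, an apparent order of 0.837. Both are crude under a scatter of 2 mM, so I commit to 1 for each.

Now I read down the columns, in blocks of 2.5 min. In the north-west run the first block gives 59.0 mM and the last 5.10 mM, a share of 0.0864. Starting material is the limiting reagent there, 200 mM against 500 mM. Counted by product made, [starting material]·[partner] still stands at 0.456 of its start. The gain has fallen further than that count, so the product made does not account for the fall in the north-west run.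

So I follow one molecule of starting material that is not yet product: block by block, its chance of becoming product shrinks. Adding the runs to beat the scatter, the blocks give 221 mM, 66.8 mM, 31.1 mM and 9.30 mM. The fade ratio is the factor by which one block's gain exceeds the next's, and I take it as the cube root of first over last: 2.87, a reading with wide scatter. That is a time constant of 2.37 min.

If the blocks keep fading so, everything after a last block adds up to that block's gain divided by the fade ratio less one. For the north-west run this tail is 2.72 mM. The south run has the same charge, and 60 min lies 20.0 blocks past the last reading. I therefore reckon 91.8 mM, or 45.9% of its starting material.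

The forecast gives orders of 1 and 0.95 and 70% (56% to 81%), higher than my figure, on its reading that the stall “is time-dependent catalyst loss”.

The flask gives 43.9% in the south run, 87.8 mM of product and 2 percentage points under my reckoning, with orders of 1.0 and 1.0.

    2 free catalyst ⇌ catalyst dimer, settled at all times (23.70 M⁻¹)
    catalyst dimer + starting material + partner → product + catalyst dimer (112.8 M⁻² min⁻¹)
    starting material → decomposed substrate (0.1632 min⁻¹)
    partner → lost reagent (0.1176 min⁻¹)

Starting material has a second exit, to decomposed substrate, with a rate constant of 0.163 min⁻¹, a mean life of 6.13 min on that exit. Used on the north run, the fade ratio turns its last block of 7.80 mM into a tail of 4.16 mM, an end reckoned at 41.5% of its starting material.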